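(The rate constants are made up; the run is a simulation.)

You want to know which form holds most of the D at the end of each flask, and how much of it.

| flask | D | X | time |
|---|---|---|---|
| epsilon | 0.19 M | 0.190 M | 12 h |
| theta | 0.19 M | 0.470 M | 12 h |

    X → G (k1 = 0.0019 s⁻¹)
    D + X → E (k2 = 0.012 M⁻¹ s⁻¹)
    D + X → Q (k3 = 5.2 × 10⁻⁵ M⁻¹ s⁻¹)
    D + X → D.X (k4 = 0.0047 M⁻¹ s⁻¹)

- which of these there is most of at the end, counted by the D in it, epsilon (Q / E / D / D.X)
- which of these there is most of at the end, counted by the D in it, theta (Q / E / D / D.X)
- amount of the one of these that there is most of at the end, in percent of the D charged, epsilon
- amount of the one of these that there is most of at the end, in percent of the D charged, theta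

Start by counting half-lives. The passing of X into G alone halves X every 0.10 h, and the 12 h hold 118 such half-lives, so the end depends on how X divides, not on the clock. Each X either becomes G or meets D, and each of the three steps of D with X consumes one X per D. Divide the constant of the loss to G by the sum of those three constants: this partition concentration K, 0.113 M, is the c(D) at which X is shared equally between G and D.

In epsilon, c(D) starts at 0.19 M, above K, so D takes 62.6% of the X at first. If that share held in epsilon, 37.4% of D would survive. But the share falls with c(D), so this estimate is too low. Dividing the two rate laws gives the exact balance: X consumed equals D consumed plus K times the natural logarithm of charged over remaining D, the second term being the X that became G. After so many half-lives you take X consumed as the charged X.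

The balance has no direct solution, so you iterate. In epsilon the charges are equal, so the surviving fraction is the exponential of minus that fraction times the charged c(D) over K. For epsilon, feeding in the first estimate gives 53.5%, which overshoots. For epsilon, the midpoint of the two returns 46.7%, and averaging that midpoint with its return gives 46.1%. The selectivity for E among converted D is 71.6%, so in epsilon you reckon E at 38.6%, behind D.

In theta, taking the surviving fraction as zero inside the balance gives 8.47%, and two feedbacks bring it to 7.49%. In theta you then reckon E at 66.2%, ahead of D.

The forecast says D at 46.2% in epsilon and E at 66.3% in theta, on the ground that “the outcome is set by how X splits between its first-order loss and reaction with D”.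

The simulation gives D at 46.2% in epsilon, with E at 38.6%, and E at 66.3% in theta, with D at 7.47%. Now raise X in the theta flask to 1.2 M, which is 6.32 equiv of X to D. With the same K, and the surviving fraction again taken as zero inside the balance, the surviving fraction of D in this neighbour is the exponential of minus the excess of X over D divided by K, which is 0.0136%, and you reckon its E at 71.6%. That neighbouring flask ends with 0.014% of its D unreacted and E at 71.6%.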